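Self-condensation product per target at the first reading, summed over the three earlier runs, is 2.73. As a reading it barely shifts between dawn at −25 °C (2.80) and summer at −14 °C (2.75).

| flask | starting material | coupling partner | second substrate | temperature | remark | time |
|---|---|---|---|---|---|---|
| dawn | 0.10 M | 0.11 M | 0.10 M | −25 °C | run made earlier |  |
| summer | 0.10 M | 0.11 M | 0.14 M | −14 °C | run made earlier |  |
| winter | 0.10 M | 0.11 M | 0.22 M | −25 °C | run made earlier |  |
| teal | 0.10 M | 0.110 M | 0.100 M | −20 °C | everything together at the start | 4.0 h |
| green | 0.10 M (fed, over 2.5 h) | 0.110 M | 0.100 M | −20 °C | all else is in the flask from the start; the feed brings no volume worth counting | 4.0 h |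
| violet | 0.10 M | 0.110 M (in portions, 4, over 2.5 h) | 0.100 M | −20 °C | first portion at the start, last at 2.5 h | 4.0 h |
| red | 0.10 M (fed, over 2.5 h) | 0.110 M | 0.100 M |  | the addition at −40 °C, then warmed to −20 °C; the feed brings no volume worth counting | 4.0 h |

| run | time / h | self-condensation product / % | target / % |
|---|---|---|---|
| dawn | 0.200 | 12.3 | 4.4 |
| dawn | 0.333 | 16.7 | 7.5 |
| dawn | 0.500 | 24.3 | 9.0 |
| dawn | 0.833 | 31.9 | 13.9 |
| dawn | 1.33 | 40.6 | 18.6 |
| dawn | 2.50 | 44.8 | 23.1 |
| summer | 0.250 | 31.3 | 11.4 |
| summer | 0.417 | 41.3 | 17.4 |
| summer | 0.667 | 46.3 | 20.0 |
| summer | 1.33 | 55.1 | 24.6 |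
| summer | 2.00 | 57.7 | 25.8 |
| summer | 3.00 | 57.4 | 27.2 |
| winter | 0.200 | 13.0 | 4.9 |
| winter | 0.667 | 29.3 | 11.7 |
| winter | 1.00 | 35.3 | 15.2 |
| winter | 2.00 | 44.6 | 23.1 |
| winter | 2.50 | 49.5 | 21.2 |
| winter | 3.00 | 50.3 | 22.9 |

(scatter of a reading: 1 percentage point)

- percent here means starting material units held: one self-condensation product counts as two
- the analysis behind the earlier runs scatters by 1 percentage point, standard deviation
- a reading or a percentage of target counts all its forms, free or not

- which flask leads in amount of self-condensation product, in percent of the starting material charged ("all alike" within 1.5 percentage points) (teal / green / violet / red / all alike)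
- how much self-condensation product is there at the end, in percent of the starting material charged: teal
- how much self-condensation product is there at the end, in percent of the starting material charged: green
- how much self-condensation product is there at the end, in percent of the starting material charged: violet
- how much self-condensation product is there at the end, in percent of the starting material charged: red

We let self-condensation go with c(starting material) squared and target with c(starting material) times c(coupling partner). The partner's part is our assumption, since each earlier run charged 0.11 M. The rate ratio is then x = s·c(starting material)/c(coupling partner), where s is the selectivity factor, 3.01. With c(coupling partner) held and the starting material used up, the share reaching target is ln(1+x)/x, with x taken at the start. That brackets violet.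

Floor, whole charge present from the start: x = 2.73, self-condensation product 51.8%.

Ceiling, first portion held throughout: x = 10.9, self-condensation product 77.3%.

Tightened floor: the second portion comes at 0.833 h, and at that time the readings of dawn, run at −25 °C with the whole charge of coupling partner, sum to 45.8% of its starting material. We run that part at the ceiling's x and the rest at the whole charge: 61.8%.

Neither line is a strict bound: both hold c(coupling partner) fixed and take the starting material as used up. Slow feeding lowers c(starting material) in x, so green pulls the other way, and we put violet first, between 61.8% and 77.3%.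

The forecast names violet: teal 57%, green 53%, violet 59%, red 50%, on the ground that “Violet starves the partner early”. Its violet stands lower than our tightened floor.

Violet ends at 69.7% self-condensation product, higher than the tightened floor and lower than the ceiling; teal gives 55.4%, green 44.7%, red 47.1%.

starting material + coupling partner ⇌ target (K = 260 L mol⁻¹, k = 0.0642 L mol⁻¹ min⁻¹, Ea = 47.0 kJ mol⁻¹, ΔH = −7.00 kJ mol⁻¹); second substrate + coupling partner ⇌ second product (K = 3.66 L mol⁻¹, k = 0.0143 L mol⁻¹ min⁻¹, Ea = 47.0 kJ mol⁻¹, ΔH = 0 kJ mol⁻¹); 2 starting material → self-condensation product (k = 0.106 L mol⁻¹ min⁻¹, Ea = 54.0 kJ mol⁻¹); starting material + target ⇌ idle adduct, settled at all times (K = 3.30 L mol⁻¹, ΔH = −50.0 kJ mol⁻¹); starting material + target → side product (k = 0.0276 L mol⁻¹ min⁻¹, Ea = 48.0 kJ mol⁻¹); (constants at −20 °C) Just before its last addition, violet already holds 66.7%, with coupling partner at 55.4% of its whole charge. Now s on green at the end of the feed, with 41.7% starting material and 66.2% coupling partner: x = 1.72. From there to 4.00 h, green gains 14 percentage points self-condensation product against 8 points target, a ratio of 1.78.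

The readings stem from a simulated flask for substances that don't exist, and the scatter is random.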